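Which flask ends richest in complex with two exchanged, counted against two plus three exchanged, when the same charge goes in by different routes?

all flasks: time 40 s

| run | starting complex | incoming ligand | remark |
|---|---|---|---|
| north | 0.50 mM | 0.900 equiv (fed, over 30 s) | all else is in the flask from the start; the feed brings no volume worth counting |
| east | 0.50 mM (fed, over 30 s) | 0.900 equiv | all else is in the flask from the start; the feed brings no volume worth counting |
| north-west | 0.50 mM | 0.900 equiv | everything together at the start |

    starting complex + incoming ligand ⇌ leaving ligand + complex with one exchanged (K1 = 5.2, k1 = 2520 M⁻¹ s⁻¹)
    complex with one exchanged + incoming ligand ⇌ leaving ligand + complex with two exchanged (K2 = 15, k2 = 5020 M⁻¹ s⁻¹)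
    complex with two exchanged + incoming ligand ⇌ leaving ligand + complex with three exchanged (K3 = 25, k3 = 1340 M⁻¹ s⁻¹)
    complex with one exchanged → decomposed reagent (k4 = 0.0312 s⁻¹)
    incoming ligand ⇌ dormant form (K5 = 1.8, k5 = 0.184 s⁻¹)

- which flask leads in share of complex with two exchanged in complex with two exchanged plus complex with three exchanged ("all alike" within 1.5 percentage points) (north / east / north-west / all alike)
- share of complex with two exchanged in complex with two exchanged plus complex with three exchanged at the end, north
- share of complex with two exchanged in complex with two exchanged plus complex with three exchanged at the end, east
- share of complex with two exchanged in complex with two exchanged plus complex with three exchanged at the end, north-west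

The incoming ligand is the limiting reagent, 0.450 mM in all. I write its balance: charged ligand is leaving ligand plus free incoming ligand plus dormant form. The dormant form follows the free ligand at 1.8 times its amount, since its forward half-life of 3.8 s is shorter than the 40 s of the run.

Let r be free incoming ligand over leaving ligand, and try 0.0500. The balance then gives 0.395 mM of leaving ligand, which asks for 0.789 exchanges per complex charged. The exchange equilibria at this r, with decomposed reagent left aside, give 0.813, so the trial holds. Three exchanged over two exchanged is then 25 times r, and the equilibrium share is 44.4%.

One chemist holds that the flasks simply reach this equilibrium. I hold that the third exchange has a clock of its own, its relaxation half-life τ: the natural log of two over the sum of its forward rate constant times free incoming ligand and its backward rate constant times leaving ligand. That gives 14.6 s. After north's feed stops, 10.0 s remain, less than τ, so any gap to equilibrium keeps 62.2% of its size. North-west has 2.74 such half-lives. I therefore commit to north standing clearly above 44.4%, with north-west near it. East lies beyond this reckoning, so I name north only against north-west.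

The forecast names north as leader, with 49% for north, 34% for east and 46% for north-west, on the ground that "The exchange steps re-equilibrate within tens of seconds". Its north value is about what one gets with everything added at the start. We both set north above north-west and part on how far north has come down.

The flasks give 58.1% for north, 45.6% for east and 45.6% for north-west, so north leads.

At 40.0 s north holds 8.28% of complex with three exchanged beside 11.5% with two exchanged, a ratio of 0.720, while 25 times its r is 1.31, and north's own readings put τ at 14.3 s against the 10.0 s after its feed. The equilibrium view gets its region on the same north flask read at 60.0 s, 30.0 s after the feed and twice τ, where the share reads 46.4%.

The constants used here were set for the occasion; what happens was integrated by code.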